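The data are simulated from invented constants; noise was put on by code.

Starting complex in the delta and gamma runs was where I began: by 120 s its reading had fallen to 2% and 4%, while side product stood at 46% and 40%.

all flasks: starting complex 0.042 M

| flask | incoming ligand | remark | time |
|---|---|---|---|
| delta | 0.044 M | run made earlier |  |
| gamma | 0.045 M | run made earlier |  |
| north-west | 0.0400 M |  | 2.0 min |
| south-east | 0.0340 M |  | 2.0 min |

| run | time / s | complex with one exchanged / % | starting complex / % | side product / % | complex with two exchanged / % |
|---|---|---|---|---|---|
| delta | 10.0 | 38 | 33 | 15 | 6 |
| delta | 30.0 | 35 | 13 | 31 | 12 |
| delta | 60.0 | 34 | 4 | 38 | 12 |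
| delta | 80.0 | 41 | 3 | 43 | 12 |
| delta | 120 | 38 | 2 | 46 | 11 |
| gamma | 10.0 | 35 | 31 | 18 | 10 |
| gamma | 20.0 | 36 | 19 | 24 | 11 |
| gamma | 30.0 | 36 | 11 | 29 | 14 |
| gamma | 60.0 | 35 | 2 | 38 | 14 |
| gamma | 120 | 37 | 4 | 40 | 16 |

(each reading ± 2 percentage points)

- percentages count the starting complex that a species holds: one side product counts as two
- what was read earlier has a scatter of 2 percentage points, one standard deviation
- a reading of starting complex is of its free form alone

* which of these there is most of at the end, counted by the starting complex in it, north-west (complex with one exchanged / complex with two exchanged / side product / starting complex)
* which of these there is most of at the end, counted by the starting complex in it, south-east (complex with one exchanged / complex with two exchanged / side product / starting complex)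
* the largest of these amounts at the end, in percent of the starting complex charged, north-west
* the largest of these amounts at the end, in percent of the starting complex charged, south-east

One side product counts as two, so I supposed that it forms when a starting complex meets a complex with one exchanged. On that supposition, incoming ligand competes with complex with one exchanged for free starting complex. I therefore folded the charges into the ratio [starting complex]/[incoming ligand], with the symmetric charge, one ligand per complex, as the unit of the scale. I took side product at the end to grow in proportion to this ratio. Delta gave 48.2% and gamma 42.9% at the symmetric charge. Their mean, 45.5%, is my competition constant, a reading and not a ratio of rates: the side product at 120 s for one ligand per complex. One number was not proven enough: the two runs differ by 5.3 percentage points against a scatter of 2 points, their ratios lie close together, and I had to assume that starting complex falls as low by 2.0 min in the new flasks as in those runs.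

So I reckoned side product largest, at 47.8% in north-west and 56.2% in south-east, above the 38% of complex with one exchanged read in delta. The forecast gave side product at 43% (38% to 47%) in north-west and, differing from me, complex with one exchanged at 35% (31% to 41%) in south-east, reasoning that “the ligand simply runs out”.

The flasks gave side product at 48.1% in north-west and side product at 53.0% in south-east.

    starting complex + incoming ligand ⇌ leaving ligand + complex with one exchanged (K = 72.0, k = 2.70 M⁻¹ s⁻¹)
    complex with one exchanged + incoming ligand ⇌ leaving ligand + complex with two exchanged (K = 1.30, k = 1.20 M⁻¹ s⁻¹)
    2 starting complex → homo dimer (k = 0.110 M⁻¹ s⁻¹)
    starting complex + complex with one exchanged → side product (k = 1.30 M⁻¹ s⁻¹)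
    starting complex ⇌ dormant form (K = 0.350, k = 0.0180 s⁻¹)

South-east ended with 3.6% of its starting complex free and 14% of its incoming ligand unbound. Its own constant came to 42.9%, against my 45.5%. With south-east's starting complex cut to 0.017 M, the constant gives 22.8% of side product. That neighbouring flask held 20.5%, and complex with one exchanged held most.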